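**Plan**

- Feature used: in ring B (O1, C2, C3, C4, C4a, C8a) the lactone carbon C2 and the ketone carbon C4 are both carboxyl-level carbons on the quaternary C3, so C3 is traced back to the prochiral C5 of a 5,5-disubstituted Meldrum's acid.
- Cuts, in retrosynthetic order: the ynone C(=O)–C(sp) bond (diyne fragment 2 off core fragment 1), the C4–C4a aryl ketone bond, the O1–C2 aryl ester bond, then the C3–farnesyl and C3–CH2 bonds.
- Forward, fragment 1: Meldrum's acid takes the propanoate arm (Michael addition) and the farnesyl arm (alkylation). Desymmetrising phenolysis with 2-iodophenol makes O1–C2. Thioester formation, zinc insertion and palladium-catalysed acylation then close ring B, the only ring formed.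
- Forward, fragment 2: dec-2-yn-1-ol gives (Z)-dec-2-enal, to which a silyl butadiyne is added. The acid chloride of fragment 1 is joined to the terminal diyne by acyl Sonogashira coupling, and the silyl ether is removed last.
- Stereochemistry: C3 (S) comes from the catalyst-controlled choice between the enantiotopic acylal carbonyls. The carbinol (S) comes from zinc–ProPhenol-controlled Re-face alkynylation, the Z alkene from syn semi-hydrogenation, and the E,E geometry from farnesyl bromide.

Key step: step 3

Assumption 1: the quinine-derived squaramide is taken to give (S)-8; if the sense is opposite, its quinidine-derived pseudo-enantiomer is used and nothing else changes.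
Assumption 2: (S,S)-ProPhenol is taken to direct the diynide to the Re face of enal 17; if the sense is opposite, (R,R)-ProPhenol is used.

Farnesyl below means (2E,6E)-3,7,11-trimethyldodeca-2,6,10-trien-1-yl.

**Route**

Step 1
Reactants: 1 Meldrum's acid; 2 tert-butyl acrylate
Product: 3 tert-butyl 3-(2,2-dimethyl-4,6-dioxo-1,3-dioxan-5-yl)propanoate
Conditions: K2CO3 (20 mol%), BnEt3NCl (10 mol%), MeCN, 50 °C; acrylate added slowly to a threefold excess of Meldrum's acid
Reagents that add atoms: none
Why: Michael addition of the Meldrum's acid anion to the acrylate, in which the surplus of the dione and the slow addition of the acceptor should hold back the second addition, the neutral bis-adduct stays in the organic phase when the acidic mono-adduct is extracted into aqueous NaHCO3, and unreacted Meldrum's acid is washed out with water.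

Step 2
Reactants: 3 tert-butyl 3-(2,2-dimethyl-4,6-dioxo-1,3-dioxan-5-yl)propanoate; 4 (2E,6E)-farnesyl bromide
Product: 5 tert-butyl 3-[5-[(2E,6E)-farnesyl]-2,2-dimethyl-4,6-dioxo-1,3-dioxan-5-yl]propanoate
Conditions: K2CO3 (1.5 equiv), DMF, 0 °C to 20 °C
Reagents that add atoms: none
Why: SN2 C-alkylation of the stabilised Meldrum's acid anion by the primary allylic bromide should give the prochiral quaternary carbon with the 2E,6E geometry untouched.

Step 3
Reactants: 5 tert-butyl 3-[5-[(2E,6E)-farnesyl]-2,2-dimethyl-4,6-dioxo-1,3-dioxan-5-yl]propanoate; 6 2-iodophenol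
Product: 8 (S)-2-[(2E,6E)-farnesyl]-2-(3-tert-butoxy-3-oxopropyl)malonic acid mono(2-iodophenyl) ester, via hemiketal ester 7 (not isolated)
Conditions: squaramide of 9-amino-9-deoxy-epi-quinine and 3,5-bis(trifluoromethyl)aniline (10 mol%), slight excess of the phenol, MTBE, −20 °C to 0 °C; aqueous citric acid work-up
Reagents that add atoms: none
Why: Proposed new method: the quinuclidine nitrogen of the catalyst takes the phenol proton while the squaramide N–H pair binds one acylal carbonyl, the ion-paired 2-iodophenoxide adds to that carbonyl, the tetrahedral intermediate collapses by cleavage of the ring C–O bond to hemiketal ester 7, and loss of acetone makes the acyl transfer irreversible and kinetically controlled. The closest known reaction type is the cinchona-catalysed enantioselective alcoholysis of prochiral cyclic anhydrides, with the esterase desymmetrisation of disubstituted malonates as the nearest case for this substrate class; phenolysis of a 5,5-disubstituted Meldrum's acid under chiral control has not been shown. No ring closes: the O1–C2 aryl ester bond forms and the temporary 1,3-dioxane-4,6-dione ring opens. The quaternary stereocentre (the future C3) is controlled by the catalyst alone, which has to tell the allylic farnesyl arm, branched at its first alkene, from the linear arm whose tert-butyl ester carbonyl offers a second hydrogen-bond acceptor. Enantiotopic-carbonyl selectivity is therefore the selectivity needed and the least secure, whereas chemoselectivity over the tert-butyl ester and the stop after one acyl transfer are secured by the strained, doubly activated acylal and by the unreactive carboxylate left after the first opening. Because the aryl group cannot migrate between the two carboxyl carbons (that would need a four-membered malonic anhydride), the configuration once set should be kept.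

Step 4
Reactants: 8 (S)-2-[(2E,6E)-farnesyl]-2-(3-tert-butoxy-3-oxopropyl)malonic acid mono(2-iodophenyl) ester
Product: 9 S-ethyl O-(2-iodophenyl) (R)-2-[(2E,6E)-farnesyl]-2-(3-tert-butoxy-3-oxopropyl)monothiomalonate (same spatial arrangement as 8; the descriptor changes because sulfur outranks oxygen)
Conditions: EtSH (3 equiv), DCC (1.2 equiv), DMAP (5 mol%), CH2Cl2, 0 °C to 20 °C
Reagents that add atoms: ethanethiol, CCS
Why: Steglich-type thioesterification, in which the acid has no α-hydrogen, so neither ketene formation nor epimerisation is possible and the aryl and tert-butyl esters should stay intact.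

Step 5
Reactants: 9 S-ethyl O-(2-iodophenyl) (R)-2-[(2E,6E)-farnesyl]-2-(3-tert-butoxy-3-oxopropyl)monothiomalonate
Product: 11 tert-butyl 3-[(3S)-3-[(2E,6E)-farnesyl]-2,4-dioxochroman-3-yl]propanoate, via arylzinc iodide 10 (not isolated)
Conditions: Zn dust (2 equiv), LiCl (2 equiv), THF, 25 °C; then Pd(PPh3)4 (5 mol%), 40 °C
Reagents that add atoms: none
Why: Direct insertion of LiCl-activated zinc into the aryl iodide followed by an intramolecular Fukuyama coupling (oxidative addition of zerovalent palladium into the C–S bond, transmetalation, reductive elimination) should form the C4–C4a ketone bond and ring B by six-membered closure, the quaternary centre having no α-hydrogen to lose.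

Step 6
Reactants: 11 tert-butyl 3-[(3S)-3-[(2E,6E)-farnesyl]-2,4-dioxochroman-3-yl]propanoate
Product: 13 3-[(3S)-3-[(2E,6E)-farnesyl]-2,4-dioxochroman-3-yl]propanoic acid, via trimethylsilyl ester 12 (not isolated)
Conditions: TMSOTf (3 equiv), 2,6-lutidine (4 equiv), CH2Cl2, 0 °C; then aqueous citric acid
Reagents that add atoms: none
Why: Silyl-triflate-mediated tert-butyl ester cleavage (O-silylation, loss of the tert-butyl cation as isobutene under lutidine buffering, hydrolysis of the silyl ester on work-up) avoids the protic acid that would attack the farnesyl alkenes.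

Step 7
Reactants: 13 3-[(3S)-3-[(2E,6E)-farnesyl]-2,4-dioxochroman-3-yl]propanoic acid
Product: 14 3-[(3S)-3-[(2E,6E)-farnesyl]-2,4-dioxochroman-3-yl]propanoyl chloride (used crude)
Conditions: 1-chloro-N,N,2-trimethylprop-1-en-1-amine (1.2 equiv), CH2Cl2, 0 °C to 20 °C
Reagents that add atoms: 1-chloro-N,N,2-trimethylprop-1-en-1-amine, CC(C)=C(Cl)N(C)C
Why: Acid chloride formation with the α-chloroenamine runs under neutral conditions and gives only an amide by-product and no HCl, so the polyene and the aryl lactone should survive.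

Step 8
Reactants: 15 dec-2-yn-1-ol
Product: 16 (Z)-dec-2-en-1-ol
Conditions: H2 (1 atm), Pd/CaCO3 poisoned with Pb(OAc)2, quinoline, EtOAc, 20 °C
Reagents that add atoms: none
Why: Syn semi-hydrogenation of the alkyne on the lead-poisoned palladium surface (Lindlar reduction) should stop at the Z alkene.

Step 9
Reactants: 16 (Z)-dec-2-en-1-ol
Product: 17 (Z)-dec-2-enal (used at once)
Conditions: Dess–Martin periodinane (1.2 equiv), NaHCO3, CH2Cl2, 0 °C
Reagents that add atoms: none
Why: Dess–Martin oxidation under bicarbonate buffer at low temperature is the standard way to reach a Z-enal without Z-to-E isomerisation.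

Step 10
Reactants: 18 1,4-bis(trimethylsilyl)buta-1,3-diyne
Product: 20 buta-1,3-diyn-1-yl(trimethyl)silane (kept as a toluene solution), via lithium diynide 19 (not isolated)
Conditions: MeLi·LiBr (1.0 equiv), Et2O, 0 °C to 20 °C; then H2O, 0 °C
Reagents that add atoms: none
Why: Mono-desilylation by attack of methyllithium at silicon should stop after one cleavage because the resulting diynide is anionic, and protonation gives the terminal diyne.

Step 11
Reactants: 17 (Z)-dec-2-enal; 20 buta-1,3-diyn-1-yl(trimethyl)silane
Product: 21 (5S,6Z)-1-(trimethylsilyl)tetradec-6-ene-1,3-diyn-5-ol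
Conditions: threefold excess of the diyne, Me2Zn (3 equiv), (S,S)-ProPhenol (20 mol%), Ph3P=O (40 mol%), toluene, 0 °C to 4 °C; aqueous NH4Cl
Reagents that add atoms: none
Why: Enantioselective alkynylation of an enal with a 1,3-diyne under the dinuclear zinc complex formed from Me2Zn and ProPhenol, whose chiral pocket should deliver the zinc diynide to the Re face of the aldehyde and so set the S carbinol.

Step 12
Reactants: 21 (5S,6Z)-1-(trimethylsilyl)tetradec-6-ene-1,3-diyn-5-ol
Product: 22 triethyl{[(5S,6Z)-1-(trimethylsilyl)tetradec-6-ene-1,3-diyn-5-yl]oxy}silane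
Conditions: TESCl (1.2 equiv), imidazole (2 equiv), CH2Cl2, 0 °C
Reagents that add atoms: chlorotriethylsilane, CC[Si](Cl)(CC)CC
Why: Imidazole-promoted O-silylation of the secondary alcohol does not touch the stereocentre.

Step 13
Reactants: 22 triethyl{[(5S,6Z)-1-(trimethylsilyl)tetradec-6-ene-1,3-diyn-5-yl]oxy}silane
Product: 23 triethyl{[(5S,6Z)-tetradec-6-ene-1,3-diyn-5-yl]oxy}silane (used at once)
Conditions: K2CO3 (20 mol%), MeOH/THF, 0 °C
Reagents that add atoms: none
Why: Base-catalysed methanolysis cleaves the C(sp)–Si bond of a diyne far faster than a secondary triethylsilyl ether.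

Step 14
Reactants: 14 3-[(3S)-3-[(2E,6E)-farnesyl]-2,4-dioxochroman-3-yl]propanoyl chloride; 23 triethyl{[(5S,6Z)-tetradec-6-ene-1,3-diyn-5-yl]oxy}silane
Product: 24 (3S)-3-[(2E,6E)-farnesyl]-3-[(8S,9Z)-3-oxo-8-(triethylsilyloxy)heptadec-9-ene-4,6-diyn-1-yl]chromane-2,4-dione
Conditions: PdCl2(PPh3)2 (3 mol%), CuI (6 mol%), Et3N (1.2 equiv), THF, 20 °C, argon
Reagents that add atoms: none
Why: Acyl Sonogashira coupling (copper diynide transmetalation to the acylpalladium chloride, reductive elimination) should form the ynone C–C bond without touching the chromandione or either stereocentre.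

Step 15
Reactants: 24 (3S)-3-[(2E,6E)-farnesyl]-3-[(8S,9Z)-3-oxo-8-(triethylsilyloxy)heptadec-9-ene-4,6-diyn-1-yl]chromane-2,4-dione
Product: 25 (3S)-3-[(2E,6E)-farnesyl]-3-[(8S,9Z)-8-hydroxy-3-oxoheptadec-9-ene-4,6-diyn-1-yl]chromane-2,4-dione (CNP0346147.1)
Conditions: HF·pyridine, pyridine, THF, 0 °C
Reagents that add atoms: none
Why: Buffered fluoride cleavage of the labile triethylsilyl ether is non-basic, so the diynone and the aryl lactone should not be attacked.

**Compound list**

1 | Meldrum's acid (2,2-dimethyl-1,3-dioxane-4,6-dione) | CC1(C)OC(=O)CC(=O)O1 | starting material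
2 | tert-butyl acrylate | C=CC(=O)OC(C)(C)C | starting material
3 | tert-butyl 3-(2,2-dimethyl-4,6-dioxo-1,3-dioxan-5-yl)propanoate | CC(C)(C)OC(=O)CCC1C(=O)OC(C)(C)OC1=O | intermediate
4 | (2E,6E)-farnesyl bromide | CC(C)=CCC/C(C)=C/CC/C(C)=C/CBr | starting material
5 | tert-butyl 3-[5-[(2E,6E)-farnesyl]-2,2-dimethyl-4,6-dioxo-1,3-dioxan-5-yl]propanoate | CC(C)(C)OC(=O)CCC1(C/C=C(\C)CC/C=C(\C)CCC=C(C)C)C(=O)OC(C)(C)OC1=O | intermediate
6 | 2-iodophenol | Oc1ccccc1I | starting material
7 | 2-hydroxypropan-2-yl 2-iodophenyl (R)-2-[(2E,6E)-farnesyl]-2-(3-tert-butoxy-3-oxopropyl)malonate (hemiketal ester, same spatial arrangement as 8) | CC(C)(C)OC(=O)CC[C@@](C(=O)OC(C)(C)O)(C/C=C(\C)CC/C=C(\C)CCC=C(C)C)C(=O)Oc1ccccc1I | intermediate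
8 | (S)-2-[(2E,6E)-farnesyl]-2-(3-tert-butoxy-3-oxopropyl)malonic acid mono(2-iodophenyl) ester | CC(C)(C)OC(=O)CC[C@@](C(=O)O)(C/C=C(\C)CC/C=C(\C)CCC=C(C)C)C(=O)Oc1ccccc1I | intermediate
9 | S-ethyl O-(2-iodophenyl) (R)-2-[(2E,6E)-farnesyl]-2-(3-tert-butoxy-3-oxopropyl)monothiomalonate | CC(C)(C)OC(=O)CC[C@@](C(=O)SCC)(C/C=C(\C)CC/C=C(\C)CCC=C(C)C)C(=O)Oc1ccccc1I | intermediate
10 | arylzinc iodide of 9 (zinc in place of iodine) | CC(C)(C)OC(=O)CC[C@@](C(=O)SCC)(C/C=C(\C)CC/C=C(\C)CCC=C(C)C)C(=O)Oc1ccccc1[Zn]I | intermediate
11 | tert-butyl 3-[(3S)-3-[(2E,6E)-farnesyl]-2,4-dioxochroman-3-yl]propanoate | CC(C)(C)OC(=O)CC[C@@]1(C/C=C(\C)CC/C=C(\C)CCC=C(C)C)C(=O)Oc2ccccc2C1=O | intermediate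
12 | trimethylsilyl 3-[(3S)-3-[(2E,6E)-farnesyl]-2,4-dioxochroman-3-yl]propanoate | C[Si](C)(C)OC(=O)CC[C@@]1(C/C=C(\C)CC/C=C(\C)CCC=C(C)C)C(=O)Oc2ccccc2C1=O | intermediate
13 | 3-[(3S)-3-[(2E,6E)-farnesyl]-2,4-dioxochroman-3-yl]propanoic acid | OC(=O)CC[C@@]1(C/C=C(\C)CC/C=C(\C)CCC=C(C)C)C(=O)Oc2ccccc2C1=O | intermediate
14 | 3-[(3S)-3-[(2E,6E)-farnesyl]-2,4-dioxochroman-3-yl]propanoyl chloride | ClC(=O)CC[C@@]1(C/C=C(\C)CC/C=C(\C)CCC=C(C)C)C(=O)Oc2ccccc2C1=O | intermediate
15 | dec-2-yn-1-ol | CCCCCCCC#CCO | starting material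
16 | (Z)-dec-2-en-1-ol | CCCCCCC/C=C\CO | intermediate
17 | (Z)-dec-2-enal | CCCCCCC/C=C\C=O | intermediate
18 | 1,4-bis(trimethylsilyl)buta-1,3-diyne | C[Si](C)(C)C#CC#C[Si](C)(C)C | starting material
19 | lithium 4-(trimethylsilyl)buta-1,3-diyn-1-ide | [Li]C#CC#C[Si](C)(C)C | intermediate
20 | buta-1,3-diyn-1-yl(trimethyl)silane | C#CC#C[Si](C)(C)C | intermediate
21 | (5S,6Z)-1-(trimethylsilyl)tetradec-6-ene-1,3-diyn-5-ol | CCCCCCC/C=C\[C@H](O)C#CC#C[Si](C)(C)C | intermediate
22 | triethyl{[(5S,6Z)-1-(trimethylsilyl)tetradec-6-ene-1,3-diyn-5-yl]oxy}silane | CCCCCCC/C=C\[C@H](O[Si](CC)(CC)CC)C#CC#C[Si](C)(C)C | intermediate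
23 | triethyl{[(5S,6Z)-tetradec-6-ene-1,3-diyn-5-yl]oxy}silane | CCCCCCC/C=C\[C@H](O[Si](CC)(CC)CC)C#CC#C | intermediate
24 | (3S)-3-[(2E,6E)-farnesyl]-3-[(8S,9Z)-3-oxo-8-(triethylsilyloxy)heptadec-9-ene-4,6-diyn-1-yl]chromane-2,4-dione | CCCCCCC/C=C\[C@H](O[Si](CC)(CC)CC)C#CC#CC(=O)CC[C@@]1(C/C=C(\C)CC/C=C(\C)CCC=C(C)C)C(=O)Oc2ccccc2C1=O | intermediate
25 | (3S)-3-[(2E,6E)-farnesyl]-3-[(8S,9Z)-8-hydroxy-3-oxoheptadec-9-ene-4,6-diyn-1-yl]chromane-2,4-dione (CNP0346147.1) | CCCCCCC/C=C\[C@H](O)C#CC#CC(=O)CC[C@@]1(C/C=C(\C)CC/C=C(\C)CCC=C(C)C)C(=O)Oc2ccccc2C1=O | target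

**Step count and risks**

Total steps: 15. Longest linear sequence: 9 steps (steps 1 to 7, then 14 and 15, from Meldrum's acid).

Steps most likely to fail:

1. Step 3 (proposed new method). The catalyst may discriminate poorly between the two enantiotopic carbonyls, because both arms begin with a CH2 group, and turnover may stall when the product acid protonates the quinuclidine. Fallback by known chemistry: from 5 and 6, the ring is opened without chiral control by base-mediated phenolysis (Et3N, toluene, 40 °C) to give the racemic aryl hydrogen malonate F1. F1 is then resolved by preparative chromatography on a chiral stationary phase, the (R)-antipode F2 being set aside. The route is rejoined at 8.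

2. Step 5. Zinc insertion may be slow or end in protodemetalation, and oxidative addition into the hindered thioester next to the quaternary carbon may lag, so that the deiodinated open-chain thioester accumulates. Fallback: from 9, iodine–magnesium exchange with i-PrMgCl·LiCl in THF at −78 °C, a temperature at which acyl migration from the neighbouring aryl ester to the metalated carbon should not compete, gives the arylmagnesium chloride F3. On warming to −40 °C this should close onto the thioester carbonyl in a Parham-type anionic cyclisation and expel the thiolate, rejoining the route at 11.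

3. Step 14. The terminal diyne may homocouple or decompose in the presence of CuI, the acid chloride may form a ketene with Et3N, and the amine hydrochloride may add to the diynone. Fallback: from 23, deprotonation with n-BuLi (THF, −78 °C) and quenching with Bu3SnCl gives the alkynylstannane F4. F4 is coupled with 14 by Stille acylation (PdCl2(PPh3)2, toluene, 60 °C) without amine or copper, rejoining the route at 24.

Further compounds
F1 | step 3 | racemic 2-[(2E,6E)-farnesyl]-2-(3-tert-butoxy-3-oxopropyl)malonic acid mono(2-iodophenyl) ester | CC(C)(C)OC(=O)CCC(C(=O)O)(C/C=C(\C)CC/C=C(\C)CCC=C(C)C)C(=O)Oc1ccccc1I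
F2 | step 3 | (R)-2-[(2E,6E)-farnesyl]-2-(3-tert-butoxy-3-oxopropyl)malonic acid mono(2-iodophenyl) ester | CC(C)(C)OC(=O)CC[C@](C(=O)O)(C/C=C(\C)CC/C=C(\C)CCC=C(C)C)C(=O)Oc1ccccc1I
F3 | step 5 | arylmagnesium chloride of 9 (magnesium in place of iodine) | CC(C)(C)OC(=O)CC[C@@](C(=O)SCC)(C/C=C(\C)CC/C=C(\C)CCC=C(C)C)C(=O)Oc1ccccc1[Mg]Cl
F4 | step 14 | tributyl{(5S,6Z)-5-[(triethylsilyl)oxy]tetradec-6-ene-1,3-diyn-1-yl}stannane | CCCCCCC/C=C\[C@H](O[Si](CC)(CC)CC)C#CC#C[Sn](CCCC)(CCCC)CCCC
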